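**Retrosynthetic overview**

- The target comes from hydrogenolysis of two benzyl ethers, after 7-O-sulfation of a 5,6,7-triol that is freed by acid cleavage of two 4-methoxybenzyl ethers on a 3,4'-di-O-benzyl-5-hydroxyflavone.
- Ring A is made last, from a C6-stannylated 3-benzyloxy-2-aryl-4-pyranone and a 4-chloro-2,3-bis(4-methoxybenzyloxy)cyclobutenone: Stille coupling forms C8–C8a, then four-electron ring opening and six-electron closure of the dienylketene form C4a–C5.
- Feature used: ring A has three contiguous oxygenated carbons C5, C6, C7 followed by C8–H. These map onto C1 (carbonyl), C2 and C3 (alkoxy) and C4 (C–H) of a squaric acid derived cyclobutenone annulated across the C8a=C4a bond of ring C.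
- The stannylpyranone comes from pyromeconic acid (ring C) by C2 bromination, O-benzylation, Suzuki coupling (ring B), C6 zincation/iodination and stannylation. The chlorocyclobutenone comes from squaric acid by silver-salt O-alkylation, monoreduction and neutral deoxychlorination.
- Ring order: ring C is bought, ring B is attached by cross-coupling, ring A is closed in the key step.

Key step: step 10

Remark: the target is taken as the free aryl hydrogen sulfate as drawn; the benzyl-protected sulfate and the target are written as free acids, the former being carried as its triethylammonium salt, and the cyclobutenone C4 stereocentre is racemic and disappears when ring A becomes aromatic.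

**Route**

Step 1
Reactants: 1 pyromeconic acid (3-hydroxy-4H-pyran-4-one)
Product: 2 2-bromo-3-hydroxy-4H-pyran-4-one
Conditions: NBS (1.05 equiv), MeCN, 0 °C to rt
Reagents that add atoms: N-bromosuccinimide, O=C1CCC(=O)N1Br
Why: Electrophilic bromination of the enol, where C2 is the only free carbon of the C2=C3 enol and is activated by O1 and the 3-OH, as in the C6 bromination of kojic acid.

Step 2
Reactants: 2 2-bromo-3-hydroxy-4H-pyran-4-one
Product: 3 3-(benzyloxy)-2-bromo-4H-pyran-4-one
Conditions: BnBr, K2CO3, DMF, rt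
Reagents that add atoms: benzyl bromide, BrCc1ccccc1
Why: Williamson etherification of the acidic 3-enol with a carbonate base that is too weak to open the pyranone ring.

Step 3
Reactants: 3 3-(benzyloxy)-2-bromo-4H-pyran-4-one; 4 [4-(benzyloxy)phenyl]boronic acid
Product: 5 3-(benzyloxy)-2-[4-(benzyloxy)phenyl]-4H-pyran-4-one
Conditions: Pd(PPh3)4 (5 mol %), K2CO3, dioxane/H2O, 80 °C
Reagents that add atoms: none
Why: Suzuki–Miyaura coupling, in which the C2–Br bond is a vinylogous acyl bromide that adds readily to zerovalent palladium while the benzyl ethers and the enone are inert to mild aqueous carbonate.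

Step 4
Reactants: 5 3-(benzyloxy)-2-[4-(benzyloxy)phenyl]-4H-pyran-4-one
Product: 7 3-(benzyloxy)-2-[4-(benzyloxy)phenyl]-6-iodo-4H-pyran-4-one, via C6-zincated pyranone 6 (not isolated)
Conditions: TMPZnCl·LiCl (1.3 equiv), THF, 25 °C; then I2, 0 °C
Reagents that add atoms: iodine, II; TMPZnCl·LiCl, CC1(C)CCCC(C)(C)N1[Zn]Cl.[Li+].[Cl-] (zinc and chlorine in 6 only)
Why: C–H zincation with a hindered zinc amide followed by iodinolysis, since C6–H next to the ring oxygen is the most acidic C–H of a 4-pyranone (the counterpart of C2–H of chromone, which this base zincates) and the zinc amide neither adds to the enone nor attacks the benzylic positions.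

Step 5
Reactants: 7 3-(benzyloxy)-2-[4-(benzyloxy)phenyl]-6-iodo-4H-pyran-4-one
Product: 8 3-(benzyloxy)-2-[4-(benzyloxy)phenyl]-6-(tributylstannyl)-4H-pyran-4-one
Conditions: (Bu3Sn)2 (1.3 equiv), Pd(PPh3)4 (5 mol %), toluene, 100 °C; chromatography on Et3N-washed silica
Reagents that add atoms: hexabutyldistannane, CCCC[Sn](CCCC)(CCCC)[Sn](CCCC)(CCCC)CCCC
Why: Palladium-catalysed stannylation of an alkenyl iodide with a distannane (oxidative addition, Sn–Sn transmetalation, C–Sn reductive elimination), which is well behaved for β-halo enones.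

Step 6
Reactants: 9 squaric acid
Product: 10 disilver squarate
Conditions: AgNO3 (2 equiv), H2O, rt, dark; filter, dry in vacuo
Reagents that add atoms: silver nitrate, [Ag+].[O-][N+](=O)[O-]
Why: Salt metathesis, driven by the insolubility of the disilver salt of this strong acid in water.

Step 7
Reactants: 10 disilver squarate; 11 4-methoxybenzyl chloride
Product: 12 3,4-bis[(4-methoxyphenyl)methoxy]cyclobut-3-ene-1,2-dione
Conditions: 11 (2.1 equiv), Et2O, rt, dark
Reagents that add atoms: none
Why: Silver-assisted O-alkylation of the squarate dianion with a benzylic chloride gives the diester under neutral conditions, whereas acid-catalysed esterification would destroy the 4-methoxybenzyl group.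

Step 8
Reactants: 12 3,4-bis[(4-methoxyphenyl)methoxy]cyclobut-3-ene-1,2-dione
Product: 13 4-hydroxy-2,3-bis[(4-methoxyphenyl)methoxy]cyclobut-2-en-1-one (racemic)
Conditions: LiAlH(OtBu)3 (1.05 equiv), THF, −78 to −20 °C; aq. KNaC4H4O6 work-up, no acid
Reagents that add atoms: none
Why: 1,2-Reduction of one carbonyl by a bulky alkoxyaluminium hydride, as used for dialkyl squarates; the remaining carbonyl is a vinylogous ester and resists a second hydride, and the new stereocentre is formed racemic and is lost in step 10.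

Step 9
Reactants: 13 4-hydroxy-2,3-bis[(4-methoxyphenyl)methoxy]cyclobut-2-en-1-one (racemic)
Product: 14 4-chloro-2,3-bis[(4-methoxyphenyl)methoxy]cyclobut-2-en-1-one (racemic)
Conditions: Me2C=C(Cl)NMe2 (1.1 equiv), CH2Cl2, −40 to 0 °C; evaporate cold, use crude at once
Reagents that add atoms: 1-chloro-N,N,2-trimethylprop-1-en-1-amine, CC(C)=C(Cl)N(C)C
Why: Deoxychlorination through the alkoxyiminium chloride, which collapses by chloride attack at C4 to the chloride and a neutral amide, so that no HCl is present to trigger the acid-catalysed 1,3-transposition of 13 to the cyclobutenedione; 14 is a vinylogous α-chloro ether that is kept cold and unpurified, and any allylic isomer from chloride return at C2 gives the same palladium allyl in step 10.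

Step 10
Reactants: 8 3-(benzyloxy)-2-[4-(benzyloxy)phenyl]-6-(tributylstannyl)-4H-pyran-4-one; 14 4-chloro-2,3-bis[(4-methoxyphenyl)methoxy]cyclobut-2-en-1-one (racemic)
Product: 18 3-(benzyloxy)-2-[4-(benzyloxy)phenyl]-5-hydroxy-6,7-bis[(4-methoxyphenyl)methoxy]-4H-chromen-4-one, via Stille adduct 15 (not isolated), via dienylketene 16 (not isolated), via 4aH-chromene-4,5-dione 17 (not isolated)
Conditions: Pd2(dba)3 (2.5 mol %), tris(2-furyl)phosphine (10 mol %), dioxane, 50 °C; then 100 °C
Reagents that add atoms: none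
Why: Zerovalent palladium adds to the allylic C–Cl bond of 14 to give an η3-oxocyclobutenyl complex, stannane 8 transmetalates and reductive elimination joins the pyranone carbon (C8a) to cyclobutenone C4 (C8), which is the known Stille coupling of 4-chlorocyclobutenones with alkenyl and heteroaryl stannanes. At 100 °C adduct 15 opens by conrotatory four-electron ring opening to dienylketene 16, and because this opening is reversible only the isomer with the pyranonyl group turned inward is consumed. Ring A then closes by disrotatory six-electron electrocyclisation of the ketene carbon (C5) onto C4a, the nucleophilic β-carbon of the O1–C8a=C4a enol ether, and dione 17 enolises to the 5-phenol 18, hydrogen-bonded to C4=O. No stereocentre remains, because C8 of 15 and C4a of 17 both become aromatic carbons. The step needs bond formation at cyclobutenone C4 and not at the alkoxy-bearing C2, which would end as the 7,8-dioxygenated isomer; C4 is the only unsubstituted allyl terminus, and the σ-bonded form with palladium on C4 keeps the vinylogous ester of the cyclobutenone intact. Closure can only go to C4a, the single C–H carbon next to C8a.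

Step 11
Reactants: 18 3-(benzyloxy)-2-[4-(benzyloxy)phenyl]-5-hydroxy-6,7-bis[(4-methoxyphenyl)methoxy]-4H-chromen-4-one
Product: 19 3-(benzyloxy)-2-[4-(benzyloxy)phenyl]-5,6,7-trihydroxy-4H-chromen-4-one
Conditions: CF3CO2H/CH2Cl2 (1:9), C6HMe5 (4 equiv), 0 °C, argon
Reagents that add atoms: none
Why: Acidolysis of the electron-rich 4-methoxybenzyl aryl ethers (SN1 cleavage, the cation being trapped by Friedel–Crafts alkylation of pentamethylbenzene), while the two benzyl ethers need far stronger acid and stay.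

Step 12
Reactants: 19 3-(benzyloxy)-2-[4-(benzyloxy)phenyl]-5,6,7-trihydroxy-4H-chromen-4-one
Product: 20 3-(benzyloxy)-2-[4-(benzyloxy)phenyl]-5,6-dihydroxy-4-oxo-4H-chromen-7-yl hydrogen sulfate
Conditions: SO3·NMe3 (1.0 equiv), Et3N (1.1 equiv), degassed DMF, 0 °C to rt, argon
Reagents that add atoms: sulfur trioxide–trimethylamine complex, C[N+](C)(C)S(=O)(=O)[O-]
Why: O-Sulfation of a phenoxide by an amine–SO3 complex, where the 7-OH para to the C4 carbonyl is the most acidic and least hindered hydroxyl (7-selective alkylation of 5,6,7-trihydroxyflavones follows the same order), the 5-OH is held in the hydrogen bond to C4=O and the 6-OH is flanked on both sides, so one equivalent should go to O7.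

Step 13
Reactants: 20 3-(benzyloxy)-2-[4-(benzyloxy)phenyl]-5,6-dihydroxy-4-oxo-4H-chromen-7-yl hydrogen sulfate
Product: 21 3,5,6-trihydroxy-2-(4-hydroxyphenyl)-4-oxo-4H-chromen-7-yl hydrogen sulfate
Conditions: H2 (1 atm), 10% Pd/C, MeOH/THF, rt; then cation-exchange resin (H+ form), 0 °C, freeze-dry
Reagents that add atoms: none
Why: Hydrogenolysis of the two benzyl ethers over palladium, to which aryl sulfate monoester salts and the flavone C2=C3 bond are stable, followed by cation exchange to set the hydrogen sulfate free.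

**Compound list**

1 | pyromeconic acid (3-hydroxy-4H-pyran-4-one) | O=c1ccocc1O | starting material
2 | 2-bromo-3-hydroxy-4H-pyran-4-one | O=c1ccoc(Br)c1O | intermediate
3 | 3-(benzyloxy)-2-bromo-4H-pyran-4-one | O=c1ccoc(Br)c1OCc1ccccc1 | intermediate
4 | [4-(benzyloxy)phenyl]boronic acid | OB(O)c1ccc(OCc2ccccc2)cc1 | starting material
5 | 3-(benzyloxy)-2-[4-(benzyloxy)phenyl]-4H-pyran-4-one | O=c1ccoc(-c2ccc(OCc3ccccc3)cc2)c1OCc1ccccc1 | intermediate
6 | chlorido{5-(benzyloxy)-6-[4-(benzyloxy)phenyl]-4-oxo-4H-pyran-2-yl}zinc, LiCl complex (not isolated) | Cl[Zn]c1cc(=O)c(OCc2ccccc2)c(-c2ccc(OCc3ccccc3)cc2)o1 | intermediate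
7 | 3-(benzyloxy)-2-[4-(benzyloxy)phenyl]-6-iodo-4H-pyran-4-one | O=c1cc(I)oc(-c2ccc(OCc3ccccc3)cc2)c1OCc1ccccc1 | intermediate
8 | 3-(benzyloxy)-2-[4-(benzyloxy)phenyl]-6-(tributylstannyl)-4H-pyran-4-one | CCCC[Sn](CCCC)(CCCC)c1cc(=O)c(OCc2ccccc2)c(-c2ccc(OCc3ccccc3)cc2)o1 | intermediate
9 | squaric acid | OC1=C(O)C(=O)C1=O | starting material
10 | disilver squarate | [Ag+].[Ag+].[O-]C1=C([O-])C(=O)C1=O | intermediate
11 | 4-methoxybenzyl chloride | COc1ccc(CCl)cc1 | starting material
12 | 3,4-bis[(4-methoxyphenyl)methoxy]cyclobut-3-ene-1,2-dione | O=C1C(=O)C(OCc2ccc(OC)cc2)=C1OCc1ccc(OC)cc1 | intermediate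
13 | 4-hydroxy-2,3-bis[(4-methoxyphenyl)methoxy]cyclobut-2-en-1-one (racemic) | O=C1C(O)C(OCc2ccc(OC)cc2)=C1OCc1ccc(OC)cc1 | intermediate
14 | 4-chloro-2,3-bis[(4-methoxyphenyl)methoxy]cyclobut-2-en-1-one (racemic) | O=C1C(Cl)C(OCc2ccc(OC)cc2)=C1OCc1ccc(OC)cc1 | intermediate
15 | 4-{5-(benzyloxy)-6-[4-(benzyloxy)phenyl]-4-oxo-4H-pyran-2-yl}-2,3-bis[(4-methoxyphenyl)methoxy]cyclobut-2-en-1-one (racemic, not isolated) | O=C1C(c2cc(=O)c(OCc3ccccc3)c(-c3ccc(OCc4ccccc4)cc3)o2)C(OCc2ccc(OC)cc2)=C1OCc1ccc(OC)cc1 | intermediate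
16 | (3E)-4-{5-(benzyloxy)-6-[4-(benzyloxy)phenyl]-4-oxo-4H-pyran-2-yl}-2,3-bis[(4-methoxyphenyl)methoxy]buta-1,3-dien-1-one (dienylketene, pyranonyl cis to C2, not isolated) | O=C=C(OCc1ccc(OC)cc1)/C(OCc1ccc(OC)cc1)=C\c1cc(=O)c(OCc2ccccc2)c(-c2ccc(OCc3ccccc3)cc2)o1 | intermediate
17 | 3-(benzyloxy)-2-[4-(benzyloxy)phenyl]-6,7-bis[(4-methoxyphenyl)methoxy]-4aH-chromene-4,5-dione (racemic, not isolated) | O=C1C(OCc3ccc(OC)cc3)=C(OCc3ccc(OC)cc3)C=C2OC(-c3ccc(OCc4ccccc4)cc3)=C(OCc3ccccc3)C(=O)C12 | intermediate
18 | 3-(benzyloxy)-2-[4-(benzyloxy)phenyl]-5-hydroxy-6,7-bis[(4-methoxyphenyl)methoxy]-4H-chromen-4-one | O=c1c(OCc2ccccc2)c(-c2ccc(OCc3ccccc3)cc2)oc2cc(OCc3ccc(OC)cc3)c(OCc3ccc(OC)cc3)c(O)c12 | intermediate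
19 | 3-(benzyloxy)-2-[4-(benzyloxy)phenyl]-5,6,7-trihydroxy-4H-chromen-4-one | O=c1c(OCc2ccccc2)c(-c2ccc(OCc3ccccc3)cc2)oc2cc(O)c(O)c(O)c12 | intermediate
20 | 3-(benzyloxy)-2-[4-(benzyloxy)phenyl]-5,6-dihydroxy-4-oxo-4H-chromen-7-yl hydrogen sulfate (carried as triethylammonium salt) | O=c1c(OCc2ccccc2)c(-c2ccc(OCc3ccccc3)cc2)oc2cc(OS(=O)(=O)O)c(O)c(O)c12 | intermediate
21 | 3,5,6-trihydroxy-2-(4-hydroxyphenyl)-4-oxo-4H-chromen-7-yl hydrogen sulfate (CNP0164757.0) | O=c1c(O)c(-c2ccc(O)cc2)oc2cc(OS(=O)(=O)O)c(O)c(O)c12 | target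

**Step count and risks**

Total step count: 13. Longest linear sequence: 9 steps (steps 1–5, then 10–13); the squaric acid branch is 4 steps (6–9) before the key step.

Steps most likely to fail:

1. Step 9. What may go wrong: the activated alcohol or the chloride ionises at C4 with help from the 2-alkoxy group, and the 4-methoxybenzyl group is then lost from oxygen to chloride, so the ring collapses to the cyclobutenedione. The fallback sets out from 13, which is acylated with methyl chloroformate and pyridine (CH2Cl2, 0 °C) to 2,3-bis[(4-methoxyphenyl)methoxy]-4-oxocyclobut-2-en-1-yl methyl carbonate F1, an allylic electrophile that does not ionise on its own. F1 and stannane 8 with Pd2(dba)3 and tris(2-furyl)phosphine in dioxane (50 °C, then 100 °C) should couple as allylic carbonates do with alkenylstannanes (oxidative addition with loss of CO2, transmetalation through the palladium methoxide) and ring-expand as in step 10, coming back to the route at 18.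

2. Step 10. What may go wrong: transmetalation from the electron-poor stannane is slow, so the palladium allyl is lost to reduction or dimerisation; or the C–C bond forms at the alkoxy-bearing allyl terminus, which would carry through to a 7,8-dioxygenated ring A. The fallback fixes the regiochemistry by carbonyl addition and sets out from iodide 7 and squarate 12.
   - Iodine–magnesium exchange of 7 (iPrMgCl·LiCl, THF, −60 °C) gives chlorido{5-(benzyloxy)-6-[4-(benzyloxy)phenyl]-4-oxo-4H-pyran-2-yl}magnesium F2.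
   - F2 adds once to 12 at −78 °C to give 4-{5-(benzyloxy)-6-[4-(benzyloxy)phenyl]-4-oxo-4H-pyran-2-yl}-4-hydroxy-2,3-bis[(4-methoxyphenyl)methoxy]cyclobut-2-en-1-one F3 (racemic).
   - Thermolysis in toluene at 110 °C under argon (Moore rearrangement, closure onto C4a) gives 3-(benzyloxy)-2-[4-(benzyloxy)phenyl]-5,8-dihydroxy-6,7-bis[(4-methoxyphenyl)methoxy]-4H-chromen-4-one F4.
   - The non-chelated 8-OH is triflated (PhNTf2, K2CO3, DMF) to 3-(benzyloxy)-2-[4-(benzyloxy)phenyl]-5-hydroxy-6,7-bis[(4-methoxyphenyl)methoxy]-4-oxo-4H-chromen-8-yl trifluoromethanesulfonate F5.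
   - Reduction of the triflate (Pd(OAc)2, 1,1'-bis(diphenylphosphino)ferrocene, HCO2H, Et3N, DMF, 70 °C) comes back to the route at 18.

3. Step 12. What may go wrong: sulfate transfer to the 6-OH as well as the 7-OH, or twofold sulfation, giving salts that can be neither separated nor assigned. The fallback sets out from 19. 2,2,2-Trichloroethyl chlorosulfate (1 equiv), Et3N and catalytic 4-(dimethylamino)pyridine in THF at −20 °C should give the neutral diester 3-(benzyloxy)-2-[4-(benzyloxy)phenyl]-5,6-dihydroxy-4-oxo-4H-chromen-7-yl 2,2,2-trichloroethyl sulfate F6, which can be chromatographed free of regioisomers and assigned by HMBC. HCO2NH4 with 10% Pd/C in MeOH then removes the trichloroethyl group and both benzyl ethers in one operation, and after the acid-form resin the route is rejoined at 21.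

**Further compounds**

F1 | step 9 | 2,3-bis[(4-methoxyphenyl)methoxy]-4-oxocyclobut-2-en-1-yl methyl carbonate (racemic) | COC(=O)OC1C(=O)C(OCc2ccc(OC)cc2)=C1OCc1ccc(OC)cc1
F2 | step 10 | chlorido{5-(benzyloxy)-6-[4-(benzyloxy)phenyl]-4-oxo-4H-pyran-2-yl}magnesium | Cl[Mg]c1cc(=O)c(OCc2ccccc2)c(-c2ccc(OCc3ccccc3)cc2)o1
F3 | step 10 | 4-{5-(benzyloxy)-6-[4-(benzyloxy)phenyl]-4-oxo-4H-pyran-2-yl}-4-hydroxy-2,3-bis[(4-methoxyphenyl)methoxy]cyclobut-2-en-1-one (racemic) | O=C1C(OCc2ccc(OC)cc2)=C(OCc2ccc(OC)cc2)C1(O)c1cc(=O)c(OCc2ccccc2)c(-c2ccc(OCc3ccccc3)cc2)o1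
F4 | step 10 | 3-(benzyloxy)-2-[4-(benzyloxy)phenyl]-5,8-dihydroxy-6,7-bis[(4-methoxyphenyl)methoxy]-4H-chromen-4-one | O=c1c(OCc2ccccc2)c(-c2ccc(OCc3ccccc3)cc2)oc2c(O)c(OCc3ccc(OC)cc3)c(OCc3ccc(OC)cc3)c(O)c12
F5 | step 10 | 3-(benzyloxy)-2-[4-(benzyloxy)phenyl]-5-hydroxy-6,7-bis[(4-methoxyphenyl)methoxy]-4-oxo-4H-chromen-8-yl trifluoromethanesulfonate | O=c1c(OCc2ccccc2)c(-c2ccc(OCc3ccccc3)cc2)oc2c(OS(=O)(=O)C(F)(F)F)c(OCc3ccc(OC)cc3)c(OCc3ccc(OC)cc3)c(O)c12
F6 | step 12 | 3-(benzyloxy)-2-[4-(benzyloxy)phenyl]-5,6-dihydroxy-4-oxo-4H-chromen-7-yl 2,2,2-trichloroethyl sulfate | O=c1c(OCc2ccccc2)c(-c2ccc(OCc3ccccc3)cc2)oc2cc(OS(=O)(=O)OCC(Cl)(Cl)Cl)c(O)c(O)c12
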